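## Analysis of the target

Suaveolindole (22) has one carbocycle, a cyclohexane numbered here C1 (exocyclic isopropylidene), C2 and C3 (methylenes), C4 (CH–CH3), C5 (quaternary: methyl and indol-3-ylmethyl) and C6 (CH carrying the 2-carboxyethyl chain). The three stereocentres are contiguous, C4 (R), C5 (R) and C6 (S), which is (1S,2R,3R) in the systematic name 3-[2-(1H-indol-3-ylmethyl)-2,3-dimethyl-6-(propan-2-ylidene)cyclohexyl]propanoic acid. The C4 methyl and the indolylmethyl arm share one ring face, so the two methyl groups are trans, and the C6 chain lies on the other face, cis to the C5 methyl. The sensitive groups are the tetrasubstituted C1=CMe2 alkene (protonation gives a tertiary cation that can move the double bond into the ring or be trapped by the carboxyl group as a lactone), the N–H indole with its free C2 position, and the carboxylic acid. No stereocentre is α to a carbonyl group, so nothing epimerises once set. The synthesis is hard because quaternary C5 sits between two tertiary stereocentres, because its bond to the indole-bearing CH2 is neopentyl and cannot be made by substitution, and because C6 must be created next to a tetrasubstituted alkene that may not move. The strategy rests on the unit C5–CH2–(indol-3-yl) with a free indole C2–H: it is the Fischer retron of the aldehyde C5–CH2–CH2–CHO, which is the linear hydroformylation product of a vinyl group on C5, so the pyrrole ring (N1, C2, C3, C3a, C7a) can be grown from a C5-vinyl group, carbon monoxide and phenylhydrazine.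

## Retrosynthetic reasoning

**22 ⇒ 21.** Only the ester C–O bond is cut. The acid is carried as its methyl ester because the chain homologation delivers that ester directly, and because a free carboxyl group beside the isopropylidene would invite lactonisation under the acidic indolisation. The forward step is a mild hydroxide saponification.

**21 ⇒ 16 + 17 + 18.** The indole bonds C2–C3, C3–C3a and N1–C2 are cut. Cutting at C5–CH2 or CH2–C3 instead would demand substitution at a neopentyl carbon or alkylation of an indole by a very hindered electrophile. The cut chosen removes the whole heterocycle and leaves a vinyl group on C5, which tolerates the bases, hydrides, radicals and peracid used earlier. Forward, rhodium-catalysed hydroformylation of 16 with 18 and hydrogen must be linear and must spare the tetrasubstituted alkene. It gives aldehyde 19, which condenses with phenylhydrazine 17 to hydrazone 20, and acid then drives the Fischer cyclisation.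

**16 ⇒ 12 (through 14 and 15).** The α-carbon of the propanoate is excised. A two-carbon acid on C6 beside an alkylidene group is the signature of a Claisen rearrangement, whereas a three-carbon chain is not. Forward, an Arndt–Eistert sequence inserts the missing carbon; the migrating group is a CH2, so no stereocentre is involved.

**12 ⇒ 9 ⇒ 8.** The C6–CH2 bond is cut with allylic transposition, returning the double bond to C6=C1 and placing oxygen on the isopropyl carbon. C1 carries no carbonyl, so enolate alkylation is not available. The [3,3] shift of the silyl ketene acetal 10 makes the C–C bond, the C6 stereocentre and the regiodefined tetrasubstituted alkene in one event. The half-chair of the cyclohexene with the C4 methyl equatorial holds the C5 vinyl group pseudoaxial, so the new bond forms on the opposite face along the axial trajectory. The other half-chair would place the incoming carbon 1,3-diaxial to the C4 methyl.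

**8 ⇒ 7 ⇒ 6 ⇒ 5 ⇒ 4.** This is a 1,3-transposition of oxygen: 8 is the transposed allylic alcohol of enone 4. The hydrazone-based version would need condensation at a carbonyl flanked by two fully substituted carbons, so a radical version is used. Reduction gives 5, epoxidation of the tetrasubstituted alkene gives 6, and thioacylation gives 7. A stannyl radical chain then removes the original oxygen, and the carbon radical at C6 opens the epoxide. Forward, the epoxidation must select the tetrasubstituted alkene over the vinyl group.

**4 ⇒ 3 ⇒ 2 ⇒ 1.** Three bonds at C5 are cut: the vinyl C=C (methylenation of a formyl group), C5–CH3 and C5–CHO. (R)-Pulegone 1 already holds the isopropylidene, the C4 stereocentre in the right configuration, the carbonyl at C6 and a single free α-position, C5. Formylation comes first and methylation second, so that the methyl group enters anti to the C4 methyl and the formyl group, the future vinyl and indolylmethyl carbon, ends up cis to it. The formyl group also fixes the regiochemistry, which a simple enolate of 1 would not, since γ-deprotonation competes.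

## Alternatives that were turned down

**Alternative 1:** The C5 methyl is read as a cleaved cyclopropane bond. In the forward key step the diazoketone A2 gives a copper carbenoid at the future C6, which adds to its 1,1-disubstituted alkene. This closes the six-membered ring and the three-membered ring of bicyclic ketone A1 at once. Reductive opening would then release the methyl group and leave an enolate at C6 for the chain.
- For: the quaternary centre forms intramolecularly with the indolylmethyl arm already attached, so neither a neopentyl substitution nor a late indole synthesis is needed. On the making of C5 it is at least as strong as the alkylation of 2.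
- Against: the single stereocentre of A2 must steer the alkene face through a flexible tether. The carbenoid can also attack the C2=C3 bond of the N-acylindole. After ring opening, the C1 ketone must become a tetrasubstituted isopropylidene beside a branched carbon, for which no dependable olefination exists. The Boc-indole must also survive dissolving-metal conditions.
- Comparison: the chosen route takes the isopropylidene and C4 from 1 and never makes a tetrasubstituted alkene by olefination. Its risk sits in one step, where that of A1 is spread over several.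

**Alternative 2:** The bonds C1–C6 and C4–C5 are cut. The forward step is a [4+2] cycloaddition of vinylallene A4 (allene central carbon = C1, propenyl terminus = C4) with the trisubstituted enal A5 (α-carbon = C5, β-carbon = C6) under a chiral oxazaborolidinium-type Lewis acid, giving cyclohexene A3.
- For: ring, all three stereocentres, isopropylidene and chain arise in one step from achiral pieces. In convergence and step count it clearly beats the chosen route, and the C5/C6 relationship follows from the enal geometry.
- Against: A5 is a β-alkyl-α-methyl enal, among the least reactive dienophiles. Both termini of A4 are substituted, so the regiochemical bias is weak. The required cis relation of the C4 methyl and the formyl group needs endo-formyl topology, whereas α-substituted enals tend to place the formyl group exo. A3 still needs selective reduction of a ring alkene conjugated to the isopropylidene, and conversion of a neopentyl aldehyde into the indolylmethyl arm.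
- Comparison: the chosen route is longer, but each stereocentre is set by substrate control from a chiral-pool centre, and the indolylmethyl arm is planned from the outset through the vinyl group.

**Alternative 3:** The bonds C3–C4 and C5–C6 are cut. The forward step is a [4+2] cycloaddition of the 2-silyloxydiene A7 (chain-bearing terminus = C6) with enal A8 (α-carbon = C5 carrying the indolylmethyl arm, β-carbon = C4) under a chiral Lewis acid, giving A6.
- For: the indole enters on a simple building block, the electron-rich diene gives good reactivity and aligned regiochemistry, and no acidic indolisation is run beside the isopropylidene. On that last point it is stronger than the chosen route.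
- Against: A6 is far from 22. The formyl group on C5 must be reduced to methyl. The silyl enol ether unveils a C2 ketone that the target lacks; it must serve to build the isopropylidene at C1 regioselectively and then be removed without moving the new alkene. The Boc-indole must also tolerate the Lewis acid.
- Comparison: the chosen route has the isopropylidene and the correct oxidation levels from the start, and it forms the heterocycle in the step before last.

Key step: step 12

Remark: 5, 6 and 7 are carried as mixtures of epimers at the carbinol carbon (6 and 7 also at the spiro carbon), because step 7 erases both centres; their SMILES leave these centres undefined.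

## Route

Step 1
Reactants: 1 (R)-pulegone [(5R)-5-methyl-2-(propan-2-ylidene)cyclohexan-1-one]
Product: 2 (2Z,3R)-2-(hydroxymethylidene)-3-methyl-6-(propan-2-ylidene)cyclohexan-1-one
Conditions: NaH, HCO2Et, EtOH (cat.), THF, 0 °C → rt; then 1 M HCl, 0 °C
Reagents that add atoms: ethyl formate, CCOC=O
Why: Crossed Claisen condensation (formylation); the only position that can end as a stable chelated β-dicarbonyl enolate is the free α′-CH2, so the reversible acylation should funnel to 2. No stereocentre is formed and the existing one carries no acidic hydrogen.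

Step 2
Reactants: 2 (2Z,3R)-2-(hydroxymethylidene)-3-methyl-6-(propan-2-ylidene)cyclohexan-1-one
Product: 3 (1S,6R)-1,6-dimethyl-2-oxo-3-(propan-2-ylidene)cyclohexane-1-carbaldehyde
Conditions: MeI, K2CO3, acetone, 40 °C
Reagents that add atoms: iodomethane, CI
Why: C-Alkylation of a β-keto aldehyde enolate. A(1,2) strain between the planar formyl-bearing carbon and the neighbouring secondary methyl should push that methyl axial, so MeI enters axially on the opposite face; the new methyl ends trans to it and the formyl group cis (1S).

Step 3
Reactants: 3 (1S,6R)-1,6-dimethyl-2-oxo-3-(propan-2-ylidene)cyclohexane-1-carbaldehyde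
Product: 4 (2R,3R)-2-ethenyl-2,3-dimethyl-6-(propan-2-ylidene)cyclohexan-1-one
Conditions: Ph3PCH3Br, KN(SiMe3)2, THF, 0 °C; then 3, −78 → 0 °C
Reagents that add atoms: methyltriphenylphosphonium bromide, C[P+](c1ccccc1)(c1ccccc1)c1ccccc1.[Br-]
Why: Wittig methylenation; the aldehyde should react far faster than the hindered cross-conjugated ketone, and it has no α-hydrogen, so the quaternary centre is untouched (its descriptor changes from S to R only through the priority rules).

Step 4
Reactants: 4 (2R,3R)-2-ethenyl-2,3-dimethyl-6-(propan-2-ylidene)cyclohexan-1-one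
Product: 5 (2R,3R)-2-ethenyl-2,3-dimethyl-6-(propan-2-ylidene)cyclohexan-1-ol (both C1 epimers)
Conditions: LiAlH4, Et2O, 0 °C; then H2O
Reagents that add atoms: none
Why: 1,2-Hydride reduction of an enone; the small hydride should reach the hindered carbonyl, and the configuration of the new carbinol centre is irrelevant because step 7 removes it.

Step 5
Reactants: 5 (2R,3R)-2-ethenyl-2,3-dimethyl-6-(propan-2-ylidene)cyclohexan-1-ol
Product: 6 (5R,6R)-5-ethenyl-2,2,5,6-tetramethyl-1-oxaspiro[2.5]octan-4-ol (diastereomer mixture at C3 and C4)
Conditions: mCPBA, NaHCO3, CH2Cl2, 0 °C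
Reagents that add atoms: 3-chloroperoxybenzoic acid (mCPBA), OOC(=O)c1cccc(Cl)c1
Why: Prilezhaev epoxidation; the electron-rich tetrasubstituted alkene, assisted by the allylic hydroxyl, should react much faster than the monosubstituted vinyl group, and the buffer protects the acid-labile epoxide. The new spiro centre is erased in step 7.

Step 6
Reactants: 6 (5R,6R)-5-ethenyl-2,2,5,6-tetramethyl-1-oxaspiro[2.5]octan-4-ol
Product: 7 O-[(5R,6R)-5-ethenyl-2,2,5,6-tetramethyl-1-oxaspiro[2.5]octan-4-yl] 1H-imidazole-1-carbothioate
Conditions: 1,1′-thiocarbonyldiimidazole, DMAP (cat.), ClCH2CH2Cl, 70 °C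
Reagents that add atoms: 1,1′-thiocarbonyldiimidazole, S=C(n1ccnc1)n1ccnc1
Why: Thioacylation of a secondary alcohol, the activation used for Barton–McCombie deoxygenation; the neutral conditions avoid alkoxide formation next to the epoxide and hence Payne rearrangement.

Step 7
Reactants: 7 O-[(5R,6R)-5-ethenyl-2,2,5,6-tetramethyl-1-oxaspiro[2.5]octan-4-yl] 1H-imidazole-1-carbothioate
Product: 8 2-[(3R,4R)-3-ethenyl-3,4-dimethylcyclohex-1-en-1-yl]propan-2-ol
Conditions: Bu3SnH, AIBN (cat.), toluene, 90 °C
Reagents that add atoms: none
Why: Barton–McCombie-type radical deoxygenation coupled to epoxide fragmentation, the radical counterpart of the Wharton transposition: stannyl radical adds to sulfur, C–O scission gives the ring radical, and the adjacent epoxide opens by C–O cleavage much faster than the radical can attack the vinyl group. The tertiary alkoxyl radical is then reduced by Bu3SnH.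

Step 8
Reactants: 8 2-[(3R,4R)-3-ethenyl-3,4-dimethylcyclohex-1-en-1-yl]propan-2-ol
Product: 9 2-[(3R,4R)-3-ethenyl-3,4-dimethylcyclohex-1-en-1-yl]propan-2-yl acetate
Conditions: Ac2O, Et3N, DMAP, CH2Cl2, rt
Reagents that add atoms: acetic anhydride, CC(=O)OC(C)=O
Why: DMAP-catalysed acylation, which is the standard way to esterify tertiary allylic alcohols; the basic medium prevents ionisation of the product.

Step 9
Reactants: 9 2-[(3R,4R)-3-ethenyl-3,4-dimethylcyclohex-1-en-1-yl]propan-2-yl acetate
Product: 12 [(1S,2R,3R)-2-ethenyl-2,3-dimethyl-6-(propan-2-ylidene)cyclohexyl]acetic acid, via silyl ketene acetal 10 (not isolated), via trimethylsilyl ester 11 (not isolated)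
Conditions: LiN(iPr)2, Me3SiCl, THF, −78 °C → 50 °C; then 1 M HCl to pH 3, 0 °C
Reagents that add atoms: none
Why: Ireland–Claisen rearrangement; the [3,3] shift of 10 forms the ring–CH2 bond and the isopropylidene together. In the half-chair with the secondary methyl equatorial the vinyl group is pseudoaxial, so the new bond should form on the opposite face along the axial trajectory (1S). Attack on the other face would be syn to the vinyl group or 1,3-diaxial to the methyl group.

Step 10
Reactants: 12 [(1S,2R,3R)-2-ethenyl-2,3-dimethyl-6-(propan-2-ylidene)cyclohexyl]acetic acid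
Product: 14 1-diazo-3-[(1S,2R,3R)-2-ethenyl-2,3-dimethyl-6-(propan-2-ylidene)cyclohexyl]propan-2-one, via mixed carbonic anhydride 13 (not isolated)
Conditions: ClCO2Et, Et3N, THF, −15 °C; then CH2N2, Et2O, 0 °C → rt
Reagents that add atoms: diazomethane, C=[N+]=[N-]
Why: First half of the Arndt–Eistert homologation; acylation of diazomethane by the mixed anhydride proceeds without strong acid, so the isopropylidene and the β-stereocentre are not at risk.

Step 11
Reactants: 14 1-diazo-3-[(1S,2R,3R)-2-ethenyl-2,3-dimethyl-6-(propan-2-ylidene)cyclohexyl]propan-2-one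
Product: 16 methyl 3-[(1S,2R,3R)-2-ethenyl-2,3-dimethyl-6-(propan-2-ylidene)cyclohexyl]propanoate, via ketene 15 (not isolated)
Conditions: PhCO2Ag (cat.), Et3N, MeOH, rt, dark
Reagents that add atoms: methanol, CO
Why: Wolff rearrangement; the silver-promoted 1,2-shift of the CH2 group gives ketene 15, which methanol traps as the ester. The migrating carbon is not stereogenic and the alkenes are inert to these conditions.

Step 12
Reactants: 16 methyl 3-[(1S,2R,3R)-2-ethenyl-2,3-dimethyl-6-(propan-2-ylidene)cyclohexyl]propanoate; 17 phenylhydrazine; 18 carbon monoxide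
Product: 21 methyl 3-[(1S,2R,3R)-2-(1H-indol-3-ylmethyl)-2,3-dimethyl-6-(propan-2-ylidene)cyclohexyl]propanoate, via aldehyde 19 (not isolated), via phenylhydrazone 20 (not isolated)
Conditions: Rh(acac)(CO)2 (1 mol%), Xantphos (2 mol%), CO/H2 (1:1, 20 bar), PhNHNH2 (1.05 equiv), THF, 80 °C; then vent, 4 wt% aq. H2SO4, THF, 65 °C
Reagents that add atoms: phenylhydrazine, NNc1ccccc1; carbon monoxide, [C-]#[O+]
Why: The rhodium hydride adds across the vinyl group with the metal on the terminal carbon, CO insertion and hydrogenolysis give the linear aldehyde 19, and 19 condenses in the same pot with 17 to hydrazone 20. Acid then converts 20 into its ene-hydrazine, a [3,3] shift forms C3–C3a, and after rearomatisation the aniline nitrogen closes the pyrrole ring by 5-exo-trig attack on the iminium carbon (N1–C2); loss of ammonia gives the indole. The closest known reaction type is the tandem hydroformylation–Fischer indole synthesis of terminal alkenes with arylhydrazines. No stereocentre is formed, and the three existing ones lie away from any enolisable or ionisable position. Linear selectivity is secured by the quaternary carbon beside the vinyl group together with the wide-bite-angle diphosphine. Chemoselectivity is secured because a tetrasubstituted alkene does not insert into the rhodium hydride and the vinyl group has no allylic hydrogen through which it could isomerise. Aldehyde 19 has a single α-CH2, so only the 2-unsubstituted 3-alkylindole can form. The acid is added only after the gas is released and is kept dilute and at moderate temperature to spare the isopropylidene; partial ester hydrolysis is harmless because step 13 completes it.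

Step 13
Reactants: 21 methyl 3-[(1S,2R,3R)-2-(1H-indol-3-ylmethyl)-2,3-dimethyl-6-(propan-2-ylidene)cyclohexyl]propanoate
Product: 22 suaveolindole, 3-[(1S,2R,3R)-2-(1H-indol-3-ylmethyl)-2,3-dimethyl-6-(propan-2-ylidene)cyclohexyl]propanoic acid
Conditions: LiOH·H2O, THF/MeOH/H2O, rt; then 1 M HCl to pH 4, 0 °C
Reagents that add atoms: lithium hydroxide, [Li+].[OH-]
Why: Ester saponification by acyl–oxygen cleavage; no stereocentre is α to the carbonyl, and cold, mild acidification keeps the isopropylidene and the indole intact.

## Compound list

1 | (R)-pulegone [(5R)-5-methyl-2-(propan-2-ylidene)cyclohexan-1-one] | C[C@@H]1CCC(=C(C)C)C(=O)C1 | starting material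
2 | (2Z,3R)-2-(hydroxymethylidene)-3-methyl-6-(propan-2-ylidene)cyclohexan-1-one | CC(C)=C1CC[C@@H](C)/C(=C/O)C1=O | intermediate
3 | (1S,6R)-1,6-dimethyl-2-oxo-3-(propan-2-ylidene)cyclohexane-1-carbaldehyde | CC(C)=C1CC[C@@H](C)[C@@](C)(C=O)C1=O | intermediate
4 | (2R,3R)-2-ethenyl-2,3-dimethyl-6-(propan-2-ylidene)cyclohexan-1-one | CC(C)=C1CC[C@@H](C)[C@@](C)(C=C)C1=O | intermediate
5 | (2R,3R)-2-ethenyl-2,3-dimethyl-6-(propan-2-ylidene)cyclohexan-1-ol (C1 epimers) | CC(C)=C1CC[C@@H](C)[C@@](C)(C=C)C1O | intermediate
6 | (5R,6R)-5-ethenyl-2,2,5,6-tetramethyl-1-oxaspiro[2.5]octan-4-ol (C3/C4 diastereomers) | CC1(C)OC12CC[C@@H](C)[C@@](C)(C=C)C2O | intermediate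
7 | O-[(5R,6R)-5-ethenyl-2,2,5,6-tetramethyl-1-oxaspiro[2.5]octan-4-yl] 1H-imidazole-1-carbothioate | CC1(C)OC12CC[C@@H](C)[C@@](C)(C=C)C2OC(=S)n1ccnc1 | intermediate
8 | 2-[(3R,4R)-3-ethenyl-3,4-dimethylcyclohex-1-en-1-yl]propan-2-ol | CC(C)(O)C1=C[C@](C)(C=C)[C@H](C)CC1 | intermediate
9 | 2-[(3R,4R)-3-ethenyl-3,4-dimethylcyclohex-1-en-1-yl]propan-2-yl acetate | CC(=O)OC(C)(C)C1=C[C@](C)(C=C)[C@H](C)CC1 | intermediate
10 | trimethyl[(1-{[2-((3R,4R)-3-ethenyl-3,4-dimethylcyclohex-1-en-1-yl)propan-2-yl]oxy}ethenyl)oxy]silane | C=C(O[Si](C)(C)C)OC(C)(C)C1=C[C@](C)(C=C)[C@H](C)CC1 | intermediate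
11 | trimethylsilyl [(1S,2R,3R)-2-ethenyl-2,3-dimethyl-6-(propan-2-ylidene)cyclohexyl]acetate | CC(C)=C1CC[C@@H](C)[C@@](C)(C=C)[C@@H]1CC(=O)O[Si](C)(C)C | intermediate
12 | [(1S,2R,3R)-2-ethenyl-2,3-dimethyl-6-(propan-2-ylidene)cyclohexyl]acetic acid | CC(C)=C1CC[C@@H](C)[C@@](C)(C=C)[C@@H]1CC(=O)O | intermediate
13 | [(1S,2R,3R)-2-ethenyl-2,3-dimethyl-6-(propan-2-ylidene)cyclohexyl]acetic ethyl carbonic anhydride | CC(C)=C1CC[C@@H](C)[C@@](C)(C=C)[C@@H]1CC(=O)OC(=O)OCC | intermediate
14 | 1-diazo-3-[(1S,2R,3R)-2-ethenyl-2,3-dimethyl-6-(propan-2-ylidene)cyclohexyl]propan-2-one | CC(C)=C1CC[C@@H](C)[C@@](C)(C=C)[C@@H]1CC(=O)C=[N+]=[N-] | intermediate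
15 | 3-[(1S,2R,3R)-2-ethenyl-2,3-dimethyl-6-(propan-2-ylidene)cyclohexyl]prop-1-en-1-one | CC(C)=C1CC[C@@H](C)[C@@](C)(C=C)[C@@H]1CC=C=O | intermediate
16 | methyl 3-[(1S,2R,3R)-2-ethenyl-2,3-dimethyl-6-(propan-2-ylidene)cyclohexyl]propanoate | CC(C)=C1CC[C@@H](C)[C@@](C)(C=C)[C@@H]1CCC(=O)OC | intermediate
17 | phenylhydrazine | NNc1ccccc1 | starting material
18 | carbon monoxide | [C-]#[O+] | starting material
19 | methyl 3-[(1S,2R,3R)-2,3-dimethyl-2-(3-oxopropyl)-6-(propan-2-ylidene)cyclohexyl]propanoate | CC(C)=C1CC[C@@H](C)[C@@](C)(CCC=O)[C@@H]1CCC(=O)OC | intermediate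
20 | methyl 3-[(1S,2R,3R)-2,3-dimethyl-2-[3-(2-phenylhydrazinylidene)propyl]-6-(propan-2-ylidene)cyclohexyl]propanoate | CC(C)=C1CC[C@@H](C)[C@@](C)(CCC=NNc2ccccc2)[C@@H]1CCC(=O)OC | intermediate
21 | methyl 3-[(1S,2R,3R)-2-(1H-indol-3-ylmethyl)-2,3-dimethyl-6-(propan-2-ylidene)cyclohexyl]propanoate | CC(C)=C1CC[C@@H](C)[C@@](C)(Cc2c[nH]c3ccccc23)[C@@H]1CCC(=O)OC | intermediate
22 | suaveolindole, 3-[(1S,2R,3R)-2-(1H-indol-3-ylmethyl)-2,3-dimethyl-6-(propan-2-ylidene)cyclohexyl]propanoic acid | CC(C)=C1CC[C@@H](C)[C@@](C)(Cc2c[nH]c3ccccc23)[C@@H]1CCC(=O)O | target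

## Step count and least certain steps

Total: 13 steps. Longest linear sequence: 13 steps (1 → 22); 17 and 18 enter in step 12.

**Step 12 (key step).** The most likely failure is an acid-driven side process during the indolisation: protonation of the tetrasubstituted alkene, followed by migration of the double bond into the ring or by lactone formation once some ester has hydrolysed, at the temperature the aldehyde hydrazone needs for its [3,3] shift. A second weakness is slow hydroformylation of the shielded vinyl group, which lets hydrogenation compete. The fallback builds the indole without acid. It sets out from 16, which is hydroformylated without 17 under the same Rh(acac)(CO)2/Xantphos conditions, and aldehyde 19 is isolated. Heating 19 with 2-iodoaniline, Pd(OAc)2 and 1,4-diazabicyclo[2.2.2]octane in DMF at 85 °C should give methyl 3-[(1S,2R,3R)-2-{3-[(2-iodophenyl)imino]propyl}-2,3-dimethyl-6-(propan-2-ylidene)cyclohexyl]propanoate F1. Its enamine tautomer undergoes oxidative addition, intramolecular Heck-type C–C closure and aromatisation, and the route is rejoined at 21.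

**Step 2.** The most likely failure is poor facial discrimination in the C-methylation, together with some O-methylation, because a formyl group exerts only modest A(1,2) strain on the neighbouring methyl group. The fallback sets out from 1. Carbomethoxylation (NaH, dimethyl carbonate, THF, reflux) gives methyl (6R)-6-methyl-2-oxo-3-(propan-2-ylidene)cyclohexane-1-carboxylate F2. Its enolate carries a larger substituent and alkylates only at carbon; methylation (MeI, K2CO3, acetone) gives methyl (1R,6R)-1,6-dimethyl-2-oxo-3-(propan-2-ylidene)cyclohexane-1-carboxylate F3. LiAlH4 reduces both carbonyl groups to (2S,3R)-2-(hydroxymethyl)-2,3-dimethyl-6-(propan-2-ylidene)cyclohexan-1-ol F4, and oxidation of both hydroxyl groups with Dess–Martin periodinane returns the route to 3.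

**Step 7.** The most likely failure is diversion of the tertiary alkoxyl radical before it is reduced, by β-scission with loss of a methyl radical or by intramolecular hydrogen abstraction. One step earlier, thioacylation of the hindered carbinol of 6 may be slow. The fallback is the Wharton transposition and sets out from 4. Nucleophilic epoxidation (H2O2, NaOH, MeOH) gives (5R,6R)-5-ethenyl-2,2,5,6-tetramethyl-1-oxaspiro[2.5]octan-4-one F5. Hydrazine hydrate with catalytic AcOH in degassed MeOH gives (5R,6R)-5-ethenyl-4-hydrazinylidene-2,2,5,6-tetramethyl-1-oxaspiro[2.5]octane F6, which fragments with loss of nitrogen and rejoins the route at 8. Its own weakness is slow condensation at the doubly flanked carbonyl, which is why it is the reserve and not the first choice.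

**Step 9.** The most likely failure is ionisation or elimination of the tertiary allylic silyl ketene acetal 10 to a diene before the hindered C–C bond next to the quaternary carbon forms. Face selectivity could also erode if the half-chair with the axial methyl group takes part. The fallback replaces the [3,3] shift by a low-temperature [2,3]-Wittig–Still rearrangement and sets out from 8.
- KH and Bu3SnCH2I in THF give tributyl[({2-[(3R,4R)-3-ethenyl-3,4-dimethylcyclohex-1-en-1-yl]propan-2-yl}oxy)methyl]stannane F7.
- n-BuLi at −78 °C gives [({2-[(3R,4R)-3-ethenyl-3,4-dimethylcyclohex-1-en-1-yl]propan-2-yl}oxy)methyl]lithium F8, which rearranges on the same ring face to [(1S,2R,3R)-2-ethenyl-2,3-dimethyl-6-(propan-2-ylidene)cyclohexyl]methanol F9.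
- Dess–Martin periodinane with NaHCO3 gives (1S,2R,3R)-2-ethenyl-2,3-dimethyl-6-(propan-2-ylidene)cyclohexane-1-carbaldehyde F10.
- Ph3P=CHCO2Me gives methyl (2E)-3-[(1S,2R,3R)-2-ethenyl-2,3-dimethyl-6-(propan-2-ylidene)cyclohexyl]prop-2-enoate F11.
- Conjugate reduction with Mg in MeOH rejoins the route at 16.

## Further compounds

F1 | step 12 | methyl 3-[(1S,2R,3R)-2-{3-[(2-iodophenyl)imino]propyl}-2,3-dimethyl-6-(propan-2-ylidene)cyclohexyl]propanoate | CC(C)=C1CC[C@@H](C)[C@@](C)(CCC=Nc2ccccc2I)[C@@H]1CCC(=O)OC
F2 | step 2 | methyl (6R)-6-methyl-2-oxo-3-(propan-2-ylidene)cyclohexane-1-carboxylate | CC(C)=C1CC[C@@H](C)C(C(=O)OC)C1=O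
F3 | step 2 | methyl (1R,6R)-1,6-dimethyl-2-oxo-3-(propan-2-ylidene)cyclohexane-1-carboxylate | CC(C)=C1CC[C@@H](C)[C@@](C)(C(=O)OC)C1=O
F4 | step 2 | (2S,3R)-2-(hydroxymethyl)-2,3-dimethyl-6-(propan-2-ylidene)cyclohexan-1-ol | CC(C)=C1CC[C@@H](C)[C@@](C)(CO)C1O
F5 | step 7 | (5R,6R)-5-ethenyl-2,2,5,6-tetramethyl-1-oxaspiro[2.5]octan-4-one | CC1(C)OC12CC[C@@H](C)[C@@](C)(C=C)C2=O
F6 | step 7 | (5R,6R)-5-ethenyl-4-hydrazinylidene-2,2,5,6-tetramethyl-1-oxaspiro[2.5]octane | CC1(C)OC12CC[C@@H](C)[C@@](C)(C=C)C2=NN
F7 | step 9 | tributyl[({2-[(3R,4R)-3-ethenyl-3,4-dimethylcyclohex-1-en-1-yl]propan-2-yl}oxy)methyl]stannane | CCCC[Sn](CCCC)(CCCC)COC(C)(C)C1=C[C@](C)(C=C)[C@H](C)CC1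
F8 | step 9 | [({2-[(3R,4R)-3-ethenyl-3,4-dimethylcyclohex-1-en-1-yl]propan-2-yl}oxy)methyl]lithium | [Li]COC(C)(C)C1=C[C@](C)(C=C)[C@H](C)CC1
F9 | step 9 | [(1S,2R,3R)-2-ethenyl-2,3-dimethyl-6-(propan-2-ylidene)cyclohexyl]methanol | CC(C)=C1CC[C@@H](C)[C@@](C)(C=C)[C@@H]1CO
F10 | step 9 | (1S,2R,3R)-2-ethenyl-2,3-dimethyl-6-(propan-2-ylidene)cyclohexane-1-carbaldehyde | CC(C)=C1CC[C@@H](C)[C@@](C)(C=C)[C@@H]1C=O
F11 | step 9 | methyl (2E)-3-[(1S,2R,3R)-2-ethenyl-2,3-dimethyl-6-(propan-2-ylidene)cyclohexyl]prop-2-enoate | CC(C)=C1CC[C@@H](C)[C@@](C)(C=C)[C@@H]1/C=C/C(=O)OC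
A1 | alternative 1 | tert-butyl 3-[(5-methyl-2-oxobicyclo[4.1.0]heptan-6-yl)methyl]-1H-indole-1-carboxylate | O=C1CC[C@@H](C)[C@]2(Cc3cn(C(=O)OC(C)(C)C)c4ccccc34)C[C@H]12
A2 | alternative 1 | tert-butyl 3-[(3R)-7-diazo-3-methyl-2-methylidene-6-oxoheptyl]-1H-indole-1-carboxylate | [N-]=[N+]=CC(=O)CC[C@@H](C)C(=C)Cc1cn(C(=O)OC(C)(C)C)c2ccccc12
A3 | alternative 2 | methyl 3-[6-formyl-5,6-dimethyl-2-(propan-2-ylidene)cyclohex-3-en-1-yl]propanoate | CC(C)=C1C=C[C@@H](C)[C@@](C)(C=O)[C@@H]1CCC(=O)OC
A4 | alternative 2 | (5E)-2-methylhepta-2,3,5-triene | CC(C)=C=C/C=C/C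
A5 | alternative 2 | methyl (4E)-5-methyl-6-oxohex-4-enoate | O=C/C(C)=C/CCC(=O)OC
A6 | alternative 3 | methyl 3-{3-[(tert-butyldimethylsilyl)oxy]-6-formyl-6-{[1-(tert-butoxycarbonyl)-1H-indol-3-yl]methyl}-5-methylcyclohex-2-en-1-yl}propanoate | C1=C(O[Si](C)(C)C(C)(C)C)C[C@@H](C)[C@@](C=O)(Cc2cn(C(=O)OC(C)(C)C)c3ccccc23)[C@@H]1CCC(=O)OC
A7 | alternative 3 | methyl (4E)-6-[(tert-butyldimethylsilyl)oxy]hepta-4,6-dienoate | C=C(O[Si](C)(C)C(C)(C)C)/C=C/CCC(=O)OC
A8 | alternative 3 | tert-butyl 3-[(2E)-2-formylbut-2-en-1-yl]-1H-indole-1-carboxylate | C/C=C(/C=O)Cc1cn(C(=O)OC(C)(C)C)c2ccccc12
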